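## Analysis of the target

The target 15 is a (2S)-flavanone: a benzene ring A fused to a dihydropyranone ring C (O1, C2, C3, C4, C4a, C8a), with an unsubstituted phenyl ring B on C2. Ring A carries the peri hydroxyl at C5, hydrogen at C6, methoxy at C7 and a saturated 3-hydroxy-3-methylbutyl chain at C8, next to the ring oxygen. C2 is the only stereocentre; it is benzylic, bound to O1 and β to the C4 carbonyl, so a C3 enolate can expel the C8a aryloxide and reclose, which racemises it and rules out base once the ketone is free. The tertiary alcohol is acid-sensitive, and while the oxygen on C8a is still a free hydroxyl, any cationic centre in the C8 chain would be captured as a cyclic ether. Three things make the synthesis hard: placing the chain at C8 and not C6 on a ring with four contiguous substituents, telling apart the two oxygens that flank the acyl carbon (future O5 and O1), and making C2 enantiopure and keeping it so. The plan rests on the C3–C4 bond: a methylene next to a carbonyl carbon is the hydrolysed form of a C3=C4 enol ether double bond, which can be made inside a six-membered ring from a vinyl group on C2 and an O-silylated enol CH2= on C4. With O1–C2 already in place as a chiral allylic aryl ether, closing ring C leaves the stereocentre untouched and delivers the ketone masked.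

## Retrosynthetic reasoning

15 ⇒ 14. The last operation only frees the C5 hydroxyl. A benzyl ether is chosen for this oxygen because it must survive base, palladium-catalysed coupling, the iridium catalyst, a silyl triflate, the ruthenium alkylidene and acidic fluoride. Hydrogenolysis removes it under neutral conditions that cannot open ring C.

14 ⇒ 13. The C4 ketone and the tertiary alcohol are released together from the silyl enol ether and the triethylsilyl ether of 13. The forward step must never leave a free C3 enolate, which would eject the C8a oxygen and scramble C2. Fluoride in a buffered acidic medium is planned for that reason, not basic fluoride.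

13 ⇒ 12. The C3=C4 double bond is cut into the two terminal olefins of 12: the vinyl group of the 1-phenylallyl ether on O1 and the CH2= of the silyl enol ether on C4. This is the only ring-C bond that can be formed without touching any bond to C2, and it gives the ketone in a form that cannot undergo β-elimination. The forward metathesis must start at the monosubstituted olefin, engage a hindered 1,1-disubstituted electron-rich olefin, and leave the allylic double bond where it is. A thermal sigmatropic shift of the allyl group is not a concern at metathesis temperatures: both ortho positions are blocked, and the open para position would be reached only on much stronger heating.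

12 ⇒ 11. The enol ether comes from the methyl ketone 11 by O-silylation. The acetyl methyl group becomes the carbon that is lost in the metathesis.

11 ⇒ 7 + 9. The O1–C2 bond is cut to the phenol 7 and the cinnamyl carbonate 9. An iridium–phosphoramidite catalyst is needed because it sends an aryloxide to the substituted allyl terminus and controls the face; a palladium allyl complex would give the linear ether. This step sets C2. The carbonate 9 comes from the alcohol 8 in one step.

7 ⇒ 6. The benzyl group is placed on the less hindered of the two hydroxyls of 6, the one with a ring hydrogen as neighbour. The hydroxyl wedged between the acyl group and the chain stays free for the etherification.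

6 ⇒ 2 + 5. The aryl–CH2 bond of the C8 chain is cut to the aryl iodide 2 and the alkylborane 5, made in the flask from the olefin 4, the silyl ether of 3. The chain is brought in saturated and already oxygenated for two reasons. An unsaturated chain could not be hydrated beside the free ortho hydroxyl without cyclising onto it. If carried further, its olefin would also compete in the metathesis and close a seven-membered ring.

2 ⇒ 1. The two open ring positions of 1 are equivalent by symmetry, so mono-iodination can give only 2.

## Alternatives that were turned down

Alternative 1: Ring C is cut at O1–C8a and C4–C4a. This leaves ring A as an aryne across C4a–C8a, and the C2–C3–C4 unit with ring B as methyl (S)-3-hydroxy-3-phenylpropanoate A2. Fluoride would unmask the aryne from an ortho-silylaryl triflate; the alkoxide of A2 would add at C8a and the C4a aryl anion would acylate on the ester, giving (S)-5-(benzyloxy)-8-[3-(benzyloxy)-3-methylbutyl]-7-methoxyflavanone A1.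
- For it: two bonds and the ring form in one step. The stereocentre arrives in A2, an easily made hydroxy ester, and its C–O bond is never broken. The C5 alkoxy group polarises the aryne in the right direction, with the nucleophile going to the remote carbon.
- Against it: attack must occur at the aryne terminus flanked by the alkyl chain. A secondary aliphatic alkoxide is a weak aryne partner, and the hydroxyl of A2 can protonate the aryl anion before acylation. Under basic fluoride A2 can undergo retro-aldol cleavage or β-elimination. A1 is a free flavanone born in a basic medium, which is exactly where C2 racemises. The pentasubstituted silyl triflate and the tertiary benzyl ether are both laborious to make.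
- Comparison: the route through A1 is stronger on convergence and on certainty of absolute configuration at the outset. The chosen route offers a neutral ring closure with the ketone masked, and a precursor reached by ordinary phenol chemistry.

Alternative 2: Only O1–C8a is cut. The precursor is an open-chain secondary alcohol at C2 with chlorine on C8a and C4 masked as a dithiane. Pd(OAc)2 with a bulky biaryl di-tert-butylphosphine and Cs2CO3 would couple the hydroxyl with the aryl chloride with retention at C2, giving (S)-5-(benzyloxy)-7-methoxy-8-(3-methyl-3-triethylsilyloxybutyl)flavanone 4-(propane-1,3-diyl dithioketal) A3.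
- For it: the carbinol can be made by very dependable asymmetric carbonyl reduction or epoxide opening, and A3 forms without any bond to C2 being broken. On security of enantiopurity this is stronger than an allylic etherification with a hindered, chelated phenoxide.
- Against it: the chloride sits on an electron-rich ring between two ortho substituents, so oxidative addition is slow. The dithiane sulfurs can bind palladium. The palladium alkoxide can undergo β-hydride elimination, giving ketone and dechlorinated arene. The dithioketal of A3 costs steps to put on and needs thiophilic or oxidative removal beside an electron-rich arene.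
- Comparison: the chosen route needs no sulfur, and its unmasking is a mild protodesilylation where A3 needs a dithioketal cleavage. It accepts in exchange a less proven stereo-defining step.

Alternative 3: The C2–C3 bond is cut. An aryl diazomethyl ketone at C4, with a benzyl group on O1, would lose nitrogen on a chiral dirhodium carboxylate such as Rh2(PTTL)4, dirhodium tetrakis(N-phthaloyl-tert-leucinate), of the appropriate handedness. The C3 carbene would insert into the benzylic C–H, forming the bond, the stereocentre and ring C at once, to give (S)-5-(tert-butyldimethylsilyloxy)-7-methoxy-8-(3-methyl-3-triethylsilyloxybutyl)flavanone A4.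
- For it: it is the most step-economic way to create C2, from an achiral precursor with a trivial O-benzyl ether. A4 would need only a desilylation to reach 15, so the route would be shorter if the insertion worked.
- Against it: the ether oxygen lies 1,5 to the carbene, so oxonium ylide formation followed by [1,2]-benzyl shift to a five-membered ring ketone is the natural course and would take the material away from A4. Six-membered C–H insertion is less favoured than five-membered. Acceptor-only carbenes give modest enantiocontrol. Cyclopropanation of either arene (Buchner reaction) also competes. The diazo ketone must be made from a di-ortho-substituted benzoic acid.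
- Comparison: the selectivity problems on the way to A4 are built into the structure. The chosen route separates the stereo-defining event, which has an established selectivity model, from a ring closure that has no comparable competing pathway.

Key step: step 8

Assumption: the (Sa,Sc,Sc) antipode of the BINOL-derived N,N-bis(1-phenylethyl)phosphoramidite is taken to give the (S)-ether 11, following the usual facial preference of this catalyst family; if the sense proves opposite, the mirror-image ligand is used and nothing else changes.

## Route

Step 1
Reactants: 1 2',6'-dihydroxy-4'-methoxyacetophenone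
Product: 2 2',6'-dihydroxy-3'-iodo-4'-methoxyacetophenone
Conditions: N-iodosuccinimide (1.0 equiv), MeCN, 0 °C, dark
Reagents that add atoms: N-iodosuccinimide, O=C1CCC(=O)N1I
Why: Electrophilic aromatic iodination of a doubly hydroxyl-activated ring; C3' and C5' of 1 are related by symmetry, so mono-iodination can give only 2, and one equivalent of reagent at low temperature limits the 3',5'-diiodide.

Step 2
Reactants: 3 2-methylbut-3-en-2-ol
Product: 4 triethyl[(2-methylbut-3-en-2-yl)oxy]silane
Conditions: TESOTf, 2,6-lutidine, CH2Cl2, 0 °C
Reagents that add atoms: triethylsilyl trifluoromethanesulfonate, CC[Si](CC)(CC)OS(=O)(=O)C(F)(F)F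
Why: Silylation of a tertiary alcohol with a silyl triflate and a hindered pyridine base; the triethylsilyl ether keeps the alcohol out of the borane, coupling, base and triflate steps and is cleaved by the acidic fluoride near the end.

Step 3
Reactants: 4 triethyl[(2-methylbut-3-en-2-yl)oxy]silane; 2 2',6'-dihydroxy-3'-iodo-4'-methoxyacetophenone
Product: 6 2',6'-dihydroxy-4'-methoxy-3'-[3-methyl-3-(triethylsilyloxy)butyl]acetophenone, via B-alkyl-9-borabicyclononane 5 (not isolated)
Conditions: 4, 9-BBN (0.5 M in THF), rt; then 2, Pd(dppf)Cl2·CH2Cl2 (5 mol%), 3 M aq. K3PO4, DMF, 60 °C
Reagents that add atoms: none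
Why: Anti-Markovnikov hydroboration of the monosubstituted olefin of 4 puts boron on the terminal carbon, and B-alkyl Suzuki–Miyaura coupling of 5 with the aryl iodide then forms the aryl–CH2 bond, a reaction that tolerates ketones and free phenols when enough base is present. The chain arrives saturated and protected, so neither a cation nor an olefin is ever placed beside the free 2'-hydroxyl.

Step 4
Reactants: 6 2',6'-dihydroxy-4'-methoxy-3'-[3-methyl-3-(triethylsilyloxy)butyl]acetophenone
Product: 7 6'-(benzyloxy)-2'-hydroxy-4'-methoxy-3'-[3-methyl-3-(triethylsilyloxy)butyl]acetophenone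
Conditions: BnBr (1.05 equiv), K2CO3 (1.1 equiv), acetone, rt to 40 °C
Reagents that add atoms: benzyl bromide, BrCc1ccccc1
Why: Williamson ether synthesis with one equivalent of electrophile; the 6'-hydroxyl has a ring hydrogen as neighbour, whereas the 2'-hydroxyl is wedged between the acyl group and the new chain and stays as the chelated phenol, so mono-benzylation should fall on O6'.

Step 5
Reactants: 8 (E)-cinnamyl alcohol
Product: 9 tert-butyl (E)-cinnamyl carbonate
Conditions: Boc2O, Bu4NHSO4 (cat.), 30% aq. NaOH, CH2Cl2, 0 °C to rt
Reagents that add atoms: di-tert-butyl dicarbonate, CC(C)(C)OC(=O)OC(=O)OC(C)(C)C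
Why: Alkoxycarbonylation of a primary allylic alcohol under phase-transfer conditions; the tert-butyl carbonate is the leaving group for the iridium step and releases only a hindered alkoxide.

Step 6
Reactants: 7 6'-(benzyloxy)-2'-hydroxy-4'-methoxy-3'-[3-methyl-3-(triethylsilyloxy)butyl]acetophenone; 9 tert-butyl (E)-cinnamyl carbonate
Product: 11 6'-(benzyloxy)-4'-methoxy-3'-[3-methyl-3-(triethylsilyloxy)butyl]-2'-[(S)-1-phenylallyloxy]acetophenone, via lithium phenoxide 10 (not isolated)
Conditions: LiOt-Bu (1.0 equiv), THF, 0 °C; then 9 (1.3 equiv), [Ir(cod)Cl]2 (2 mol%), (Sa,Sc,Sc)-BINOL N,N-bis(1-phenylethyl)phosphoramidite (4 mol%, pre-activated with n-PrNH2), THF, 50 °C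
Reagents that add atoms: none
Why: Iridium-catalysed asymmetric allylic etherification of an aryloxide with a cinnamyl carbonate: ionisation gives an (η3-1-phenylallyl)iridium complex that the phenoxide attacks at the phenyl-bearing terminus, so the branched ether forms. The face is fixed by the cyclometalated iridium–phosphoramidite, which sets C2 as S; the hindered tert-butoxide is the only other nucleophile present.

Step 7
Reactants: 11 6'-(benzyloxy)-4'-methoxy-3'-[3-methyl-3-(triethylsilyloxy)butyl]-2'-[(S)-1-phenylallyloxy]acetophenone
Product: 12 tert-butyl{[1-(6-(benzyloxy)-4-methoxy-3-[3-methyl-3-(triethylsilyloxy)butyl]-2-{[(S)-1-phenylprop-2-en-1-yl]oxy}phenyl)vinyl]oxy}dimethylsilane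
Conditions: Et3N (3 equiv), TBSOTf (1.5 equiv), CH2Cl2, 0 °C
Reagents that add atoms: tert-butyldimethylsilyl trifluoromethanesulfonate, CC(C)(C)[Si](C)(C)OS(=O)(=O)C(F)(F)F
Why: Soft enolisation of the methyl ketone (O-silylation, then loss of a methyl proton to the amine) gives the only possible enol ether; excess amine keeps the medium non-acidic so that the ionisable benzylic allylic ether and the tertiary silyl ether survive.

Step 8
Reactants: 12 tert-butyl{[1-(6-(benzyloxy)-4-methoxy-3-[3-methyl-3-(triethylsilyloxy)butyl]-2-{[(S)-1-phenylprop-2-en-1-yl]oxy}phenyl)vinyl]oxy}dimethylsilane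
Product: 13 (S)-5-(benzyloxy)-4-(tert-butyldimethylsilyloxy)-7-methoxy-8-[3-methyl-3-(triethylsilyloxy)butyl]-2-phenyl-2H-chromene
Conditions: (H2IMes)(PCy3)Cl2Ru=CHPh (second-generation Grubbs catalyst, 10 mol%), 1,4-benzoquinone (20 mol%), degassed toluene (0.005 M), 60 °C, argon sparge, dark
Reagents that add atoms: none
Why: Ring-closing olefin metathesis: the ruthenium benzylidene exchanges with the monosubstituted allyl olefin to give an alkylidene on C3, which adds in a [2+2] sense to the CH2=C(OSi)Ar unit with ruthenium on the CH2 terminus; cycloreversion of the ruthenacyclobutane releases the C3=C4 double bond and a ruthenium methylidene, and ethylene leaves the solution. The closest known reactions are the metathesis of olefin-tethered silyl enol ethers to cyclic silyl enol ethers and of 2-(allyloxy)styrenes to 2H-chromenes. Ring C is closed as a six-membered ring with an endocyclic double bond, the ortho arrangement of the two olefin-bearing atoms on ring A holding the termini close. No stereocentre is formed; C2 is a spectator and none of its four bonds is involved. The step needs initiation at the allyl terminus and not at the enol ether, which the steric difference between a monosubstituted and a 1,1-disubstituted olefin secures, and it needs the allyl double bond to stay in place, which 1,4-benzoquinone secures by scavenging ruthenium hydrides. High dilution suppresses dimerisation at the allyl terminus, and the moderate temperature keeps a sigmatropic shift of the allyl group (ortho positions blocked, para position open) out of reach. The product carries C4 as an enol ether, so ring C cannot open by β-elimination during the step.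

Step 9
Reactants: 13 (S)-5-(benzyloxy)-4-(tert-butyldimethylsilyloxy)-7-methoxy-8-[3-methyl-3-(triethylsilyloxy)butyl]-2-phenyl-2H-chromene
Product: 14 (S)-5-(benzyloxy)-8-(3-hydroxy-3-methylbutyl)-7-methoxy-2-phenylchroman-4-one
Conditions: HF·pyridine, pyridine, THF, 0 °C to rt
Reagents that add atoms: none
Why: Fluoride cleaves both Si–O bonds in a buffered acidic medium: the liberated enol is protonated at C3 at once, so no free enolate lives long enough to expel the C8a aryloxide, and C2 keeps its configuration. The benzyl ether is untouched.

Step 10
Reactants: 14 (S)-5-(benzyloxy)-8-(3-hydroxy-3-methylbutyl)-7-methoxy-2-phenylchroman-4-one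
Product: 15 (S)-5-hydroxy-8-(3-hydroxy-3-methylbutyl)-7-methoxy-2-phenylchroman-4-one
Conditions: H2 (1 atm), 10% Pd/C, EtOAc, rt
Reagents that add atoms: none
Why: Catalytic hydrogenolysis of an aryl benzyl ether; the exocyclic primary benzyl ether should be cleaved much faster than the ring C2–O1 bond or the aryl ketone, and the freed hydroxyl chelates the C4 carbonyl.

## Compound list

1 | 2',6'-dihydroxy-4'-methoxyacetophenone | CC(=O)c1c(O)cc(OC)cc1O | starting material
2 | 2',6'-dihydroxy-3'-iodo-4'-methoxyacetophenone | CC(=O)c1c(O)cc(OC)c(I)c1O | intermediate
3 | 2-methylbut-3-en-2-ol | C=CC(C)(C)O | starting material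
4 | triethyl[(2-methylbut-3-en-2-yl)oxy]silane | C=CC(C)(C)O[Si](CC)(CC)CC | intermediate
5 | 9-[3-methyl-3-(triethylsilyloxy)butyl]-9-borabicyclo[3.3.1]nonane | CC[Si](CC)(CC)OC(C)(C)CCB1C2CCCC1CCC2 | intermediate
6 | 2',6'-dihydroxy-4'-methoxy-3'-[3-methyl-3-(triethylsilyloxy)butyl]acetophenone | CC(=O)c1c(O)cc(OC)c(CCC(C)(C)O[Si](CC)(CC)CC)c1O | intermediate
7 | 6'-(benzyloxy)-2'-hydroxy-4'-methoxy-3'-[3-methyl-3-(triethylsilyloxy)butyl]acetophenone | CC(=O)c1c(OCc2ccccc2)cc(OC)c(CCC(C)(C)O[Si](CC)(CC)CC)c1O | intermediate
8 | (E)-cinnamyl alcohol | OC/C=C/c1ccccc1 | starting material
9 | tert-butyl (E)-cinnamyl carbonate | CC(C)(C)OC(=O)OC/C=C/c1ccccc1 | intermediate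
10 | lithium 2-acetyl-3-(benzyloxy)-5-methoxy-6-[3-methyl-3-(triethylsilyloxy)butyl]phenolate | CC(=O)c1c(OCc2ccccc2)cc(OC)c(CCC(C)(C)O[Si](CC)(CC)CC)c1[O-].[Li+] | intermediate
11 | 6'-(benzyloxy)-4'-methoxy-3'-[3-methyl-3-(triethylsilyloxy)butyl]-2'-[(S)-1-phenylallyloxy]acetophenone | CC(=O)c1c(OCc2ccccc2)cc(OC)c(CCC(C)(C)O[Si](CC)(CC)CC)c1O[C@H](c1ccccc1)C=C | intermediate
12 | tert-butyl{[1-(6-(benzyloxy)-4-methoxy-3-[3-methyl-3-(triethylsilyloxy)butyl]-2-{[(S)-1-phenylprop-2-en-1-yl]oxy}phenyl)vinyl]oxy}dimethylsilane | C=C(O[Si](C)(C)C(C)(C)C)c1c(OCc2ccccc2)cc(OC)c(CCC(C)(C)O[Si](CC)(CC)CC)c1O[C@H](c1ccccc1)C=C | intermediate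
13 | (S)-5-(benzyloxy)-4-(tert-butyldimethylsilyloxy)-7-methoxy-8-[3-methyl-3-(triethylsilyloxy)butyl]-2-phenyl-2H-chromene | COc1cc(OCc2ccccc2)c2c(c1CCC(C)(C)O[Si](CC)(CC)CC)O[C@H](c1ccccc1)C=C2O[Si](C)(C)C(C)(C)C | intermediate
14 | (S)-5-(benzyloxy)-8-(3-hydroxy-3-methylbutyl)-7-methoxy-2-phenylchroman-4-one | COc1cc(OCc2ccccc2)c2c(c1CCC(C)(C)O)O[C@H](c1ccccc1)CC2=O | intermediate
15 | (S)-5-hydroxy-8-(3-hydroxy-3-methylbutyl)-7-methoxy-2-phenylchroman-4-one | COc1cc(O)c2c(c1CCC(C)(C)O)O[C@H](c1ccccc1)CC2=O | target

## Step count and least certain steps

Total step count: 10. Longest linear sequence: 8 steps (1 → 2 → 6 → 7 → 11 → 12 → 13 → 14 → 15). Steps 2 and 5 are side branches.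

Step 8 (key step).
- What may go wrong: ring closure may be slow or fail, because the 1,1-disubstituted silyl enol ether is twisted out of the arene plane between two ortho ethers, and peri repulsion between the C4 silyloxy and C5 benzyloxy groups builds up in the product. Prolonged heating then favours catalyst decay to ruthenium hydrides and migration of the allyl or ring double bond into conjugation with C2, which destroys the stereocentre. Dimerisation at the allyl terminus and light-induced electrocyclic opening of the chromene are further losses.
- Fallback: give up metathesis and set C2 by catalyst-controlled conjugate addition, setting out from 7 and returning at 14. Phenol 7 would be condensed with N,N-dimethylformamide dimethyl acetal (toluene, 90 °C) to (E)-1-[6-(benzyloxy)-2-hydroxy-4-methoxy-3-(3-methyl-3-triethylsilyloxybutyl)phenyl]-3-(dimethylamino)prop-2-en-1-one F1. Aqueous HCl in THF would close the pyranone and strip the silyl ether, giving 5-(benzyloxy)-8-(3-hydroxy-3-methylbutyl)-7-methoxy-4H-chromen-4-one F2. Addition of phenylboronic acid to C2 with Pd(OCOCF3)2 and the tert-butyl pyridine-oxazoline ligand antipode that leads to the S product (NH4PF6, water, 1,2-dichloroethane, 60 °C) would give 14.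

Step 6.
- What may go wrong: the chelated, doubly ortho-substituted lithium phenoxide may attack the allyl complex sluggishly. The product, which carries a good aryloxide leaving group, may also re-ionise on the catalyst, eroding both the branched-to-linear preference and the enantiopurity.
- Fallback: make the C2–O1 bond by substitution with inversion and create the olefin afterwards, setting out from 7 and returning at 11. Mitsunobu reaction of 7 with (R)-3-chloro-1-phenylpropan-1-ol (PPh3, DIAD, THF, 0 °C) would give 6'-(benzyloxy)-2'-[(S)-3-chloro-1-phenylpropoxy]-4'-methoxy-3'-[3-methyl-3-(triethylsilyloxy)butyl]acetophenone F3. Displacement of chloride with sodium benzeneselenolate (from PhSeSePh and NaBH4, fully consumed before addition, EtOH) would give 6'-(benzyloxy)-4'-methoxy-3'-[3-methyl-3-(triethylsilyloxy)butyl]-2'-[(S)-1-phenyl-3-(phenylselanyl)propoxy]acetophenone F4. Oxidation with H2O2 (THF, 0 °C to rt) and syn-elimination of the selenoxide would give 11.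

Step 4.
- What may go wrong: site selectivity of O-benzylation may be incomplete, with alkylation at the hindered 2'-hydroxyl or at both oxygens, since the steric difference between the two chelating hydroxyls is only one ortho alkyl group.
- Fallback: let symmetry decide the O-benzylation instead of the iodination, setting out from 1 and returning at 7. Mono-benzylation of 1 (BnBr, K2CO3, acetone) can give only one mono-ether, 2'-(benzyloxy)-6'-hydroxy-4'-methoxyacetophenone F5. Iodination with N-iodosuccinimide (CH2Cl2, 0 °C) should then fall ortho to the remaining chelated hydroxyl and give 6'-(benzyloxy)-2'-hydroxy-3'-iodo-4'-methoxyacetophenone F6. The other open site, para to that hydroxyl, lies between the methoxy and the bulkier benzyloxy group, and any isomer formed there would have to be separated. Coupling of F6 with 5 under the conditions of step 3 would give 7. This order also spares the coupling its second free phenol.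

Step 10.
- What may go wrong: over-reduction, that is hydrogenolysis of the benzylic C2–O1 bond with opening of ring C, or reduction of the aryl ketone, competing with removal of the benzyl group.
- Fallback: a non-reductive, chelation-assisted dealkylation from 14 to 15. MgBr2·OEt2 in toluene/Et2O at gentle reflux should cleave only the benzyl ether peri to the C4 carbonyl through a six-membered magnesium chelate. No new compound arises on the way.

## Further compounds

F1 | step 8 | (E)-1-[6-(benzyloxy)-2-hydroxy-4-methoxy-3-(3-methyl-3-triethylsilyloxybutyl)phenyl]-3-(dimethylamino)prop-2-en-1-one | CN(C)/C=C/C(=O)c1c(OCc2ccccc2)cc(OC)c(CCC(C)(C)O[Si](CC)(CC)CC)c1O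
F2 | step 8 | 5-(benzyloxy)-8-(3-hydroxy-3-methylbutyl)-7-methoxy-4H-chromen-4-one | O=C1C=COc2c1c(OCc1ccccc1)cc(OC)c2CCC(C)(C)O
F3 | step 6 | 6'-(benzyloxy)-2'-[(S)-3-chloro-1-phenylpropoxy]-4'-methoxy-3'-[3-methyl-3-(triethylsilyloxy)butyl]acetophenone | CC(=O)c1c(OCc2ccccc2)cc(OC)c(CCC(C)(C)O[Si](CC)(CC)CC)c1O[C@H](c1ccccc1)CCCl
F4 | step 6 | 6'-(benzyloxy)-4'-methoxy-3'-[3-methyl-3-(triethylsilyloxy)butyl]-2'-[(S)-1-phenyl-3-(phenylselanyl)propoxy]acetophenone | CC(=O)c1c(OCc2ccccc2)cc(OC)c(CCC(C)(C)O[Si](CC)(CC)CC)c1O[C@H](c1ccccc1)CC[Se]c1ccccc1
F5 | step 4 | 2'-(benzyloxy)-6'-hydroxy-4'-methoxyacetophenone | CC(=O)c1c(O)cc(OC)cc1OCc1ccccc1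
F6 | step 4 | 6'-(benzyloxy)-2'-hydroxy-3'-iodo-4'-methoxyacetophenone | CC(=O)c1c(OCc2ccccc2)cc(OC)c(I)c1O
F0 | step 10 | none | none
A1 | alternative 1 | (S)-5-(benzyloxy)-8-[3-(benzyloxy)-3-methylbutyl]-7-methoxyflavanone | COc1cc(OCc2ccccc2)c2c(c1CCC(C)(C)OCc1ccccc1)O[C@H](c1ccccc1)CC2=O
A2 | alternative 1 | methyl (S)-3-hydroxy-3-phenylpropanoate | O[C@H](c1ccccc1)CC(=O)OC
A3 | alternative 2 | (S)-5-(benzyloxy)-7-methoxy-8-(3-methyl-3-triethylsilyloxybutyl)flavanone 4-(propane-1,3-diyl dithioketal) | COc1cc(OCc2ccccc2)c2c(c1CCC(C)(C)O[Si](CC)(CC)CC)O[C@H](c1ccccc1)CC21SCCCS1
A4 | alternative 3 | (S)-5-(tert-butyldimethylsilyloxy)-7-methoxy-8-(3-methyl-3-triethylsilyloxybutyl)flavanone | COc1cc(O[Si](C)(C)C(C)(C)C)c2c(c1CCC(C)(C)O[Si](CC)(CC)CC)O[C@H](c1ccccc1)CC2=O
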